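**Retrosynthetic overview**

1. Numbering (drimane type): C11 = OCH2; ring B = C5, C6, C7=C8, C9, C10; ring A = C10, C1=C2, C3(=O), C4(CH3)2, C5.
2. Ring A is opened at C1=C2: intramolecular aldol condensation of a C3 methyl ketone onto a formyl group on C10 (ring A is closed last).
3. Ring B is opened at C5–C6 and C9–C10: intermolecular catalytic asymmetric Diels–Alder reaction of an (E)-dienyl ether of the coumarin phenol with a β-tert-alkyl (E)-2-methyl enal (ring B is closed first).
4. Feature that carries the strategy: ring B is a cyclohexene whose C7=C8 alkene, C8 methyl, C9–CH2OAr (cis to C1, trans to the C10 methyl) and trans C5–H/C10–CH3 are those of the endo adduct of a 1,2-disubstituted diene with an (E)-2-methyl enal.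
5. The diene comes from the phenol and a dienol by Mitsunobu etherification; the enal comes from an α,α-dimethyl acetoacetate by reduction, double oxidation and Wittig formyl-olefination, without protecting groups.

Key step: step 6

Assumption: the sense of induction is taken from the binding model for 2-substituted acroleins with this catalyst family (formyl C–H held by the ring oxygen, s-trans enal, one phenyl group screening the rear face); on this basis the (3aR)-catalyst is specified, and the (3aS)-catalyst would be used if the sense proved opposite.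

**Route**

Step 1
Reactants: 1 (2E)-3-methylpent-2-en-4-yn-1-ol
Product: 2 (2E)-3-methylpenta-2,4-dien-1-ol
Conditions: H2 (1 atm), Pd/CaCO3 (5%, Pb(OAc)2-poisoned Lindlar catalyst), quinoline, EtOAc, 0 °C → rt, stopped after 1 equiv H2
Reagents that add atoms: none
Why: Lindlar semi-hydrogenation delivers one equivalent of H2 to the terminal alkyne and should stop at the vinyl group, while the trisubstituted (2E)-alkene is untouched, so the diene geometry is inherited from 1.

Step 2
Reactants: 2 (2E)-3-methylpenta-2,4-dien-1-ol; 3 isofraxidin (7-hydroxy-6,8-dimethoxy-2H-chromen-2-one)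
Product: 4 6,8-dimethoxy-7-{[(2E)-3-methylpenta-2,4-dien-1-yl]oxy}-2H-chromen-2-one
Conditions: PPh3, DIAD, THF, 0 °C → rt
Reagents that add atoms: none
Why: Mitsunobu etherification, in which the acidic 7-OH of the coumarin displaces the oxyphosphonium of the primary allylic alcohol by SN2 at C1, so the (2E)-geometry is kept and no ionisable dienyl halide is needed.

Step 3
Reactants: 5 methyl 2,2-dimethyl-3-oxobutanoate
Product: 6 2,2-dimethylbutane-1,3-diol (racemic)
Conditions: LiAlH4, THF, 0 °C → rt; then Na2SO4·10H2O
Reagents that add atoms: none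
Why: LiAlH4 hydride reduction takes both the ester and the ketone to alcohols; the new carbinol centre forms as a racemate and is erased in step 4.

Step 4
Reactants: 6 2,2-dimethylbutane-1,3-diol
Product: 7 2,2-dimethyl-3-oxobutanal
Conditions: (COCl)2, DMSO, CH2Cl2, −78 °C; then Et3N, −78 → 0 °C
Reagents that add atoms: none
Why: Swern oxidation converts both hydroxyl groups under anhydrous, non-acidic conditions, and the keto aldehyde cannot enolise between its carbonyl groups because C2 is quaternary.

Step 5
Reactants: 7 2,2-dimethyl-3-oxobutanal; 8 2-(triphenyl-λ5-phosphanylidene)propanal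
Product: 9 (2E)-2,4,4-trimethyl-5-oxohex-2-enal
Conditions: toluene, 100 °C, sealed vessel
Reagents that add atoms: none
Why: Wittig olefination with a formyl-stabilised ylide, which reacts only at the aldehyde (the hindered methyl ketone is inert to stabilised ylides) and should give the (E)-enal under thermodynamic control, CHO trans to the tert-alkyl group.

Step 6
Reactants: 4 6,8-dimethoxy-7-{[(2E)-3-methylpenta-2,4-dien-1-yl]oxy}-2H-chromen-2-one; 9 (2E)-2,4,4-trimethyl-5-oxohex-2-enal
Product: 10 (1R,2S,6S)-2-{[(6,8-dimethoxy-2-oxo-2H-chromen-7-yl)oxy]methyl}-1,3-dimethyl-6-(2-methyl-3-oxobutan-2-yl)cyclohex-3-ene-1-carbaldehyde (drimane numbering: 5S,9S,10R)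
Conditions: (3aR)-1-(2-methylphenyl)-3,3-diphenyltetrahydro-1H,3H-pyrrolo[1,2-c][1,3,2]oxazaborole (20 mol%), Tf2NH (18 mol%), CH2Cl2, −78 → −40 °C; 9 in twofold excess
Reagents that add atoms: none
Why: The protonated oxazaborolidine binds the formyl oxygen of 9 and lowers the enal LUMO, and diene 4 adds in a concerted, asynchronous [4+2] cycloaddition in which C5–C6 runs ahead of C9–C10; the closest known reactions are the oxazaborolidinium-catalysed Diels–Alder additions of acyclic dienes to 2-methylacrolein and (E)-2-methylbut-2-enal. Ring B is closed in this one intermolecular cycloaddition as a cyclohexene, with C5–C6 and C9–C10 formed and C7=C8 left behind. C10 (R) is set by the catalyst: in the s-trans enal complex of the (3aR)-catalyst one phenyl group covers the Re face of the α-carbon, so the diene should add to its Si face. C5 (S) follows from suprafacial addition to the (E)-alkene (H5 trans to the C10 methyl), and C9 (S) from the endo orientation of the formyl group over the (E)-diene, which places CH2OAr cis to CHO. The step needs ortho regiochemistry, endo topology and one enal face: only the unsubstituted diene terminus C6 can reach the β-carbon next to the quaternary centre (and a terminal diene substituent normally outweighs a 2-methyl group, as in 1-vinylcyclohexene-type dienes), the endo preference is the usual one for Lewis-acid-bound α-methyl enals and enones with (E)-1-substituted acyclic dienes, and the face is fixed by the catalyst.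

Step 7
Reactants: 10 (1R,2S,6S)-2-{[(6,8-dimethoxy-2-oxo-2H-chromen-7-yl)oxy]methyl}-1,3-dimethyl-6-(2-methyl-3-oxobutan-2-yl)cyclohex-3-ene-1-carbaldehyde
Product: 12 7-{[(1S,4aS,8aR)-2,5,5,8a-tetramethyl-6-oxo-1,4,4a,5,6,8a-hexahydronaphthalen-1-yl]methoxy}-6,8-dimethoxy-2H-chromen-2-one (target; drimane numbering 5S,9S,10R), via β-hydroxy ketone 11 (not isolated)
Conditions: TsOH·H2O (20 mol%), benzene, 80 °C, Dean–Stark trap
Reagents that add atoms: none
Why: Acid-catalysed intramolecular aldol condensation (Robinson-type closure, 6-(enolendo)-exo-trig): the acetyl methyl is the only enolisable position, its enol adds to the C10 formyl group to give aldol 11, and loss of water gives the C1=C2 enone, while C5, C9 and C10 carry no acidic hydrogen, so the trans ring fusion set in step 6 is kept.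

**Compound list**

1 | (2E)-3-methylpent-2-en-4-yn-1-ol | C#C/C(C)=C/CO | starting material
2 | (2E)-3-methylpenta-2,4-dien-1-ol | C=C/C(C)=C/CO | intermediate
3 | isofraxidin (7-hydroxy-6,8-dimethoxy-2H-chromen-2-one) | COc1cc2ccc(=O)oc2c(OC)c1O | starting material
4 | 6,8-dimethoxy-7-{[(2E)-3-methylpenta-2,4-dien-1-yl]oxy}-2H-chromen-2-one | COc1cc2ccc(=O)oc2c(OC)c1OC/C=C(\C)C=C | intermediate
5 | methyl 2,2-dimethyl-3-oxobutanoate | COC(=O)C(C)(C)C(C)=O | starting material
6 | 2,2-dimethylbutane-1,3-diol (racemic) | CC(O)C(C)(C)CO | intermediate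
7 | 2,2-dimethyl-3-oxobutanal | CC(=O)C(C)(C)C=O | intermediate
8 | 2-(triphenyl-λ5-phosphanylidene)propanal | CC(C=O)=P(c1ccccc1)(c1ccccc1)c1ccccc1 | starting material
9 | (2E)-2,4,4-trimethyl-5-oxohex-2-enal | CC(=O)C(C)(C)/C=C(\C)C=O | intermediate
10 | (1R,2S,6S)-2-{[(6,8-dimethoxy-2-oxo-2H-chromen-7-yl)oxy]methyl}-1,3-dimethyl-6-(2-methyl-3-oxobutan-2-yl)cyclohex-3-ene-1-carbaldehyde | COc1cc2ccc(=O)oc2c(OC)c1OC[C@H]1C(C)=CC[C@H](C(C)(C)C(C)=O)[C@@]1(C)C=O | intermediate
11 | 7-{[(1S,4aS,8aR)-8-hydroxy-2,5,5,8a-tetramethyl-6-oxo-1,4,4a,5,6,7,8,8a-octahydronaphthalen-1-yl]methoxy}-6,8-dimethoxy-2H-chromen-2-one (either C8 carbinol epimer) | COc1cc2ccc(=O)oc2c(OC)c1OC[C@H]1C(C)=CC[C@@H]2C(C)(C)C(=O)CC(O)[C@]21C | intermediate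
12 | 7-{[(1S,4aS,8aR)-2,5,5,8a-tetramethyl-6-oxo-1,4,4a,5,6,8a-hexahydronaphthalen-1-yl]methoxy}-6,8-dimethoxy-2H-chromen-2-one | COc1cc2ccc(=O)oc2c(OC)c1OC[C@H]1C(C)=CC[C@@H]2C(C)(C)C(=O)C=C[C@]21C | target

**Count**

Total steps: 7. Longest linear sequence: 5 steps (steps 3, 4, 5, 6, 7, from compound 5); the diene branch is steps 1 and 2.

**Steps most likely to fail**

Step 6. The enal carries a quaternary carbon on its β-carbon, a case beyond the tested range of this catalyst family, so cycloaddition may be slower than Lewis-acid ionisation of the dienyl aryl ether or oligomerisation of the diene. The coumarin carbonyl may also tie up the catalyst, and endo or facial selectivity may erode if the temperature has to be raised. The fallback sets out from dienol 2 and comes back at target 12, bringing in the coumarin last. Silylation of 2 (t-BuPh2SiCl, imidazole, CH2Cl2) should give tert-butyl{[(2E)-3-methylpenta-2,4-dien-1-yl]oxy}diphenylsilane F1. Its Diels–Alder reaction with 9 under the AlBr3-activated (3aR)-oxazaborolidine, a stronger chiral Lewis acid that the silyl ether tolerates up to −20 °C, should give the silyloxymethyl adduct (1R,2S,6S)-2-{[(tert-butyldiphenylsilyl)oxy]methyl}-1,3-dimethyl-6-(2-methyl-3-oxobutan-2-yl)cyclohex-3-ene-1-carbaldehyde F2. Aldol condensation as in step 7 should give the silyl-protected enone (4aR,5S,8aS)-5-{[(tert-butyldiphenylsilyl)oxy]methyl}-1,1,4a,6-tetramethyl-4a,5,8,8a-tetrahydronaphthalen-2(1H)-one F3, and Bu4NF in THF the primary alcohol (4aR,5S,8aS)-5-(hydroxymethyl)-1,1,4a,6-tetramethyl-4a,5,8,8a-tetrahydronaphthalen-2(1H)-one F4. Mitsunobu etherification of F4 with isofraxidin 3 (PPh3, DIAD, THF) then gives 12.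

Step 5. The neopentyl-type aldehyde may be olefinated too slowly by the weakly nucleophilic formyl ylide, with evaporative loss of the volatile keto aldehyde or a second olefination of the product on long heating. The fallback sets out from 7 and comes back at 9, using a more nucleophilic ylide and adjusting the oxidation level afterwards. Wittig reaction of 7 with ethyl 2-(triphenyl-λ5-phosphanylidene)propanoate (toluene, 80 °C) should give ethyl (2E)-2,4,4-trimethyl-5-oxohex-2-enoate F5. Reduction of ester and ketone with i-Bu2AlH (CH2Cl2, −78 °C) should give (2E)-2,4,4-trimethylhex-2-ene-1,5-diol F6, and Dess–Martin periodinane oxidation of both hydroxyl groups gives 9.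

Step 7. Hot acid may move the C7=C8 double bond, or the condensation may stall at the aldol stage because the formyl group on quaternary C10 is hindered. The fallback sets out from 10 and comes back at 12 under non-acidic, stepwise conditions. The kinetic lithium enolate of the methyl ketone (LiN(SiMe3)2, THF, −78 °C) should add to the formyl group to give aldol 11, now isolated. Mesylation (MsCl, Et3N, CH2Cl2, 0 °C) should give 7-{[(1S,4aS,8aR)-8-(methanesulfonyloxy)-2,5,5,8a-tetramethyl-6-oxo-1,4,4a,5,6,7,8,8a-octahydronaphthalen-1-yl]methoxy}-6,8-dimethoxy-2H-chromen-2-one F7, and E1cB elimination with DBU gives 12.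

**Further compounds**

F1 | step 6 | tert-butyl{[(2E)-3-methylpenta-2,4-dien-1-yl]oxy}diphenylsilane | C=C/C(C)=C/CO[Si](c1ccccc1)(c1ccccc1)C(C)(C)C
F2 | step 6 | (1R,2S,6S)-2-{[(tert-butyldiphenylsilyl)oxy]methyl}-1,3-dimethyl-6-(2-methyl-3-oxobutan-2-yl)cyclohex-3-ene-1-carbaldehyde | CC(C)(C)[Si](OC[C@H]1C(C)=CC[C@H](C(C)(C)C(C)=O)[C@@]1(C)C=O)(c1ccccc1)c1ccccc1
F3 | step 6 | (4aR,5S,8aS)-5-{[(tert-butyldiphenylsilyl)oxy]methyl}-1,1,4a,6-tetramethyl-4a,5,8,8a-tetrahydronaphthalen-2(1H)-one | CC(C)(C)[Si](OC[C@H]1C(C)=CC[C@@H]2C(C)(C)C(=O)C=C[C@]21C)(c1ccccc1)c1ccccc1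
F4 | step 6 | (4aR,5S,8aS)-5-(hydroxymethyl)-1,1,4a,6-tetramethyl-4a,5,8,8a-tetrahydronaphthalen-2(1H)-one | OC[C@H]1C(C)=CC[C@@H]2C(C)(C)C(=O)C=C[C@]21C
F5 | step 5 | ethyl (2E)-2,4,4-trimethyl-5-oxohex-2-enoate | CCOC(=O)/C(C)=C/C(C)(C)C(C)=O
F6 | step 5 | (2E)-2,4,4-trimethylhex-2-ene-1,5-diol (racemic at C5) | CC(O)C(C)(C)/C=C(\C)CO
F7 | step 7 | 7-{[(1S,4aS,8aR)-8-(methanesulfonyloxy)-2,5,5,8a-tetramethyl-6-oxo-1,4,4a,5,6,7,8,8a-octahydronaphthalen-1-yl]methoxy}-6,8-dimethoxy-2H-chromen-2-one | COc1cc2ccc(=O)oc2c(OC)c1OC[C@H]1C(C)=CC[C@@H]2C(C)(C)C(=O)CC(OS(C)(=O)=O)[C@]21C
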